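**Assumption:** 3-(chloromethyl)furan (5) is taken as purchased; if not at hand it is one step from furan-3-ylmethanol (SOCl2, pyridine).

## The problem

The target is a C25 monocyclic sesterterpenoid. Numbering used here: ring carbons C1–C6 of the 1,2,6-trimethylcyclohex-2-ene (C1 quaternary, C2=C3 the olefin, C6 the CH–CH3); chain carbons C1′–C10′ counted from the ring, with (E)-olefins C3′=C4′ and C7′=C8′ (methyls on C3′ and C7′); C10′ is bound to C4 of a furan-2(5H)-one. The chain is a regular head-to-tail isoprenoid whose two olefin geometries can be bought in geraniol derivatives, so it is a problem of joining, and the hard question is where to join it: C1 is fully substituted and C1′ is neopentyl, so SN2 at C1′ is blocked and a radical at C1′ is a 2,2-disubstituted but-3-enyl radical open to 1,2-vinyl shift with ring expansion. The only stereocentres are C1 (R) and C6 (R), adjacent, one quaternary and one tertiary, with the two methyl groups trans, so that the chain is cis to the C6 methyl and H-6 is cis to the C1 methyl; nothing else in the molecule can control them, so the absolute sense must come from a reagent and the first centre set must relay to the second. The feature that makes the key step possible is that C1 is flanked by two methyl-bearing ring carbons, C2 and C6, that differ only in oxidation level (C2=C3 olefin, C5–C6 saturated): with H2 removed from C5–C6 the ring is a 1,1-disubstituted 2,6-dimethylcyclohexa-2,5-diene with a mirror plane through C1 and C4, which is the Birch pattern of 2,6-dimethylbenzoic acid with the ipso carbon as C1 and the carboxyl carbon as the C1 methyl. Because that methyl is cis to H-6, a carboxyl group in its place sits on exactly the ring face to which hydrogen must be delivered. Sensitive groups are the butenolide (base, hydride, carbanions; it is unveiled last), the skipped ring diene of the intermediates (olefin migration) and three trisubstituted olefins (acid, electrophiles, unselective hydrogenation).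

## Retrosynthesis

**22 ⇒ 18 (via 20).** The lactone carbonyl and the C5 methylene oxidation level are taken back to a 3-alkylfuran. The furan is inert to the enolate, LiAlH4, hot KOH and cationic iridium used earlier, none of which the butenolide would survive; a methyl-ketone precursor would need a ketal on and off plus an α-hydroxylation. The forward reaction must oxidise the furan regioselectively and faster than three trisubstituted olefins.

**18 ⇒ 14 (via 15, 16).** The C1 methyl is taken back to a carboxyl group. This costs three functional-group steps, but the carboxyl group is what activates the arene for dearomatisation and what anchors the hydrogenation catalyst. The deoxygenation has to be ionic, since a radical on this carbon is again a 2,2-disubstituted but-3-enyl radical.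

**14 ⇒ 13 (key).** The C5–H and C6–H bonds are cut. Precursor 13 has no stereocentre at all (mirror plane through C1, C4, the carboxyl carbon and C1′), while 14 has both. The forward reaction must pick one of two enantiotopic ring olefins, add H2 on the carboxyl face, stop after one olefin, and leave the chain olefins and the furan alone.

**13 ⇒ 11 + 10.** The C1–C1′ bond at the quaternary carbon is cut into a C9 arene and a C16 iodide. A cut one bond further out (C1′–C2′) would need a nucleophile or radical on neopentyl C1′; a cut at C2′–C3′ would need a halogen of defined geometry on C3′, which geranyl building blocks do not offer. At C1–C1′ the ring is the nucleophile (enediolate 12 from Birch reduction of 11) and the chain an unhindered primary iodide; ring, quaternary carbon and ring–chain bond arise together. The forward reaction asks that reduction of the hindered benzoate be regular and that alkylation beat E2.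

**10 ⇒ 7 (via 9, 8).** The C1′–I bond is taken back to the terminal olefin of a 1,3-diene by anti-Markovnikov hydroboration. This makes C1′ a one-carbon extension of a geranyl terminus; the forward reaction must be selective for the terminal CH2=.

**7 ⇒ 4 + 5; 4 ⇒ 3 ⇒ 1.** The C9′–C10′ bond is cut into an allylic acetate and the furylmethyl Grignard reagent 6 (from 5); C1′ comes from a Wittig methylenation of enal 3, itself from allylic oxidation of geranyl acetate 1 (via 2). Both (E)-olefins of the target are thus bought with 1 and never made.

## Roads not taken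

**Alternative 1:** (the most obvious) Cut the two ring C–CH3 bonds at C6 and C1. The forward key step is a copper-catalysed asymmetric conjugate addition of a methyl nucleophile (Me3Al or Me2Zn, Cu(OTf)2 with a chiral phosphoramidite) to the 2-alkylcyclohexenone A1, followed by trapping of the enolate with MeI to give A2. Enol triflate A3 and a methyl cross-coupling would then give 18. The relative configuration would be right (MeI enters trans to the new C6 methyl), and the sequence from iodide 10 is about as long as the chosen one. It is not preferred because three of its steps are stereo- or regio-defining C–C bond formations on the full chain, each in the least favourable variant of its class: an α-branched enone is a poor conjugate acceptor, the resulting enolate must be C-methylated at a fully substituted carbon, and C1 is set by substrate control alone. The chosen plan sets both centres in one catalyst-controlled event on an achiral precursor, with only functional-group changes after it.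

**Alternative 2:** Cut C1–C1′ with chirality transfer: Johnson–Claisen rearrangement of the cis-allylic alcohol A4 with triethyl orthoacetate would place a CH2CO2Et group on C1 from the face of the C–O bond and give A5. It is not preferred because A4 already needs two stereocentres in a 1,4-cis relation across a tetrasubstituted olefin, for which there is no short enantioselective access, so the stereo problem is moved and not solved. The [3,3] shift must also deliver carbon to a fully substituted olefin terminus syn to the neighbouring methyl. A5 ends at C2′, so the chain would still have to be joined by an sp3–sp2 coupling that needs a stereodefined vinyl halide.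

**Alternative 3:** The biomimetic cut: ring bond C1–C2 together with return of the C1 methyl to C2 and of H-6 to C1, i.e. acid-induced cyclisation of the acyclic furanoterpene A6 with a 1,2-hydride and a 1,2-methyl shift. It is not preferred because proton loss from the first cyclohexyl cation (to cyclogeranyl-type olefins) is expected to outrun two consecutive shifts, and no reagent controls the absolute sense. In the usual antiperiplanar course of the two shifts the methyl groups on C1 and C6 would end cis, whereas the target has them trans.

Key step: step 7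

## Route

**Step 1**
Reactants: 1 (2E)-3,7-dimethylocta-2,6-dien-1-yl acetate (geranyl acetate)
Product: 3 (2E,6E)-3,7-dimethyl-8-oxoocta-2,6-dien-1-yl acetate, via 8-hydroxygeranyl acetate 2 (not isolated)
Conditions: SeO2 (0.1 equiv), t-BuOOH (3 equiv), salicylic acid (0.1 equiv), CH2Cl2, rt; filtration, then MnO2 (excess) on the crude mixture, CH2Cl2, rt
Reagents that add atoms: tert-butyl hydroperoxide, CC(C)(C)OO (source of the oxygen atom, relayed by SeO2, O=[Se]=O)
Why: Riley-type allylic oxidation (ene reaction, then [2,3]-sigmatropic shift) attacks the (E)-methyl of the terminal trisubstituted olefin, the 2,3-olefin being deactivated by the allylic acetate; MnO2 then oxidises only the allylic alcohol 2 to the enal with the 6E geometry kept.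

**Step 2**
Reactants: 3 (2E,6E)-3,7-dimethyl-8-oxoocta-2,6-dien-1-yl acetate
Product: 4 (2E,6E)-3,7-dimethylnona-2,6,8-trien-1-yl acetate
Conditions: Ph3PCH3Br (1.15 equiv), KN(SiMe3)2 (1.1 equiv), THF, −78 → 0 °C
Reagents that add atoms: methyltriphenylphosphonium bromide, C[P+](c1ccccc1)(c1ccccc1)c1ccccc1.[Br-]
Why: Wittig methylenation; the unstabilised ylide should react with the enal far faster than with the acetate at low temperature, and the new carbon is the future C1′.

**Step 3**
Reactants: 4 (2E,6E)-3,7-dimethylnona-2,6,8-trien-1-yl acetate; 5 3-(chloromethyl)furan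
Product: 7 3-[(3E,7E)-4,8-dimethyldeca-3,7,9-trien-1-yl]furan, via furan-3-ylmethylmagnesium chloride 6 (not isolated)
Conditions: 5, Mg, THF, 0 °C (slow addition); then 4, Li2CuCl4 (5 mol %), THF, −30 → 0 °C
Reagents that add atoms: none
Why: Copper-catalysed cross-coupling of a Grignard reagent with a primary allylic acetate, a standard entry to 3-furyl terpenoids; substitution at the α-carbon is favoured because the γ-carbon is fully substituted, so the olefin geometry is kept.

**Step 4**
Reactants: 7 3-[(3E,7E)-4,8-dimethyldeca-3,7,9-trien-1-yl]furan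
Product: 9 (3E,7E)-10-(furan-3-yl)-3,7-dimethyldeca-3,7-dien-1-ol, via B-alkyl-9-BBN adduct 8 (not isolated)
Conditions: 9-BBN (1.1 equiv), THF, 0 °C → rt; then NaOH (3 M), H2O2 (30%), 0 °C → rt
Reagents that add atoms: hydrogen peroxide, OO
Why: Hydroboration–oxidation; 9-BBN should add boron to the terminal CH2= of the diene, since monosubstituted olefins react far faster than trisubstituted ones and the furan is inert, leaving the adjacent (E)-olefin in place.

**Step 5**
Reactants: 9 (3E,7E)-10-(furan-3-yl)-3,7-dimethyldeca-3,7-dien-1-ol
Product: 10 3-[(3E,7E)-10-iodo-4,8-dimethyldeca-3,7-dien-1-yl]furan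
Conditions: I2, PPh3, imidazole, CH2Cl2, 0 °C → rt, dark
Reagents that add atoms: iodine, II
Why: Appel-type iodination of an unhindered primary alcohol under neutral conditions that furan and olefins tolerate.

**Step 6**
Reactants: 11 2,6-dimethylbenzoic acid; 10 3-[(3E,7E)-10-iodo-4,8-dimethyldeca-3,7-dien-1-yl]furan
Product: 13 1-[(3E,7E)-10-(furan-3-yl)-3,7-dimethyldeca-3,7-dien-1-yl]-2,6-dimethylcyclohexa-2,5-diene-1-carboxylic acid, via dilithium enediolate 12 (not isolated)
Conditions: 11 (1.5 equiv), Li (about 3 equiv per 11, added until the blue colour just persists), NH3(l)/THF, −78 °C; then 10 (1.0 equiv) in THF, −78 → −33 °C; NH4Cl, evaporation of NH3, aq. HCl to pH 3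
Reagents that add atoms: none
Why: Birch reductive alkylation: the carboxylate steers reduction to the ipso and para carbons and the resulting enediolate is alkylated at C1 by the primary iodide, which builds the ring, the quaternary carbon and the ring–chain bond in one operation; 13 has a mirror plane, so no stereochemistry is at stake, and adding no excess lithium protects the furan of 10.

**Step 7**
Reactants: 13 1-[(3E,7E)-10-(furan-3-yl)-3,7-dimethyldeca-3,7-dien-1-yl]-2,6-dimethylcyclohexa-2,5-diene-1-carboxylic acid
Product: 14 (1S,6R)-1-[(3E,7E)-10-(furan-3-yl)-3,7-dimethyldeca-3,7-dien-1-yl]-2,6-dimethylcyclohex-2-ene-1-carboxylic acid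
Conditions: [Ir(cod)(L)]BArF (2 mol %; cod = cycloocta-1,5-diene; L = (Sa,S)-Bn-SIPHOX, 7-(diphenylphosphanyl)-7′-(4-benzyl-4,5-dihydrooxazol-2-yl)-1,1′-spirobiindane; BArF = B[3,5-(CF3)2C6H3]4), Et3N (0.5 equiv), H2 (6 atm), MeOH/THF, 25–45 °C, stopped at 1.0 equiv of H2
Reagents that add atoms: none
Why: Proposed new method: under H2 the cationic iridium precatalyst loses cyclooctadiene and the carboxylate of 13 binds the metal through oxygen, so that only a ring olefin in the β,γ-position can reach the iridium hydride; insertion and reductive elimination then deliver both hydrogens to C5 and C6 on the ring face that carries the carboxylate. The closest known reaction type is the carboxy-directed iridium-catalysed asymmetric hydrogenation of β,γ-unsaturated acids with chiral spiro phosphine–oxazoline ligands, together with desymmetrising hydrogenations of Birch-derived cyclohexa-1,4-dienes; new is its use to tell apart two enantiotopic β,γ-olefins across a quaternary α-carbon. No ring is closed. C6 is controlled by the chelate: H-6 enters cis to CO2H, which leaves the C6 methyl cis to the chain, the future trans-dimethyl relation. C1 becomes stereogenic only through the choice between the enantiotopic olefins C2=C3 and C5=C6, and that choice is made by the ligand, whose aryl groups and oxazoline substituent should leave room for the chain-bearing half of the chelate in one of the two diastereomeric arrangements only; the ligand antipode that gives (1S,6R) is to be fixed in a first screen. Chemoselectivity is expected because the chain olefins and the furan cannot chelate and such catalysts are sluggish without the carboxylate anchor; over-reduction should be slow for the major enantiomer, whose remaining olefin is the mismatched one, and fast for the minor one, which should raise the ee of 14 as conversion proceeds.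

**Step 8**
Reactants: 14 (1S,6R)-1-[(3E,7E)-10-(furan-3-yl)-3,7-dimethyldeca-3,7-dien-1-yl]-2,6-dimethylcyclohex-2-ene-1-carboxylic acid
Product: 15 [(1S,6R)-1-[(3E,7E)-10-(furan-3-yl)-3,7-dimethyldeca-3,7-dien-1-yl]-2,6-dimethylcyclohex-2-en-1-yl]methanol
Conditions: LiAlH4 (3 equiv), THF, 0 °C → reflux; aqueous NaOH work-up
Reagents that add atoms: none
Why: Hydride reduction of a hindered carboxylic acid; C1 is quaternary and C6 is not α to the carbonyl, so neither centre can epimerise, and olefins and furan are inert.

**Step 9**
Reactants: 15 [(1S,6R)-1-[(3E,7E)-10-(furan-3-yl)-3,7-dimethyldeca-3,7-dien-1-yl]-2,6-dimethylcyclohex-2-en-1-yl]methanol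
Product: 16 (1S,6R)-1-[(3E,7E)-10-(furan-3-yl)-3,7-dimethyldeca-3,7-dien-1-yl]-2,6-dimethylcyclohex-2-ene-1-carbaldehyde
Conditions: Dess–Martin periodinane (1.3 equiv), pyridine (3 equiv), CH2Cl2, 0 °C → rt
Reagents that add atoms: none
Why: Dess–Martin oxidation of a neopentyl primary alcohol; the aldehyde has no α-hydrogen, and the buffered medium spares the furan.

**Step 10**
Reactants: 16 (1S,6R)-1-[(3E,7E)-10-(furan-3-yl)-3,7-dimethyldeca-3,7-dien-1-yl]-2,6-dimethylcyclohex-2-ene-1-carbaldehyde
Product: 18 3-[(3E,7E)-4,8-dimethyl-10-[(1R,6R)-1,2,6-trimethylcyclohex-2-en-1-yl]deca-3,7-dien-1-yl]furan, via hydrazone 17 (not isolated)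
Conditions: N2H4·H2O (10 equiv), KOH (5 equiv), diethylene glycol, 130 °C, then 200 °C with removal of water
Reagents that add atoms: none
Why: Wolff–Kishner reduction (Huang-Minlon procedure), the classical way to turn a neopentyl formyl group into methyl; the path is ionic (diazenyl anion, then a carbanion protonated by solvent), which avoids the but-3-enyl radical that a radical deoxygenation would pass through, and furan and unactivated olefins are base-stable.

**Step 11**
Reactants: 18 3-[(3E,7E)-4,8-dimethyl-10-[(1R,6R)-1,2,6-trimethylcyclohex-2-en-1-yl]deca-3,7-dien-1-yl]furan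
Product: 20 5-hydroxy-4-[(3E,7E)-4,8-dimethyl-10-[(1R,6R)-1,2,6-trimethylcyclohex-2-en-1-yl]deca-3,7-dien-1-yl]furan-2(5H)-one (both C5 epimers), via furan endoperoxide 19 (not isolated)
Conditions: O2, visible light, tetraphenylporphyrin (cat.), i-Pr2NEt (5 equiv), CH2Cl2, −78 °C
Reagents that add atoms: dioxygen, O=O
Why: [4+2] cycloaddition of singlet oxygen to the furan, then Kornblum–DeLaMare-type opening of the endoperoxide: the hindered base removes the bridgehead hydrogen remote from the chain, so that carbon becomes the carbonyl and the hemiacetal lies next to the chain; at −78 °C the furan should react much faster than the trisubstituted olefins undergo the ene reaction.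

**Step 12**
Reactants: 20 5-hydroxy-4-[(3E,7E)-4,8-dimethyl-10-[(1R,6R)-1,2,6-trimethylcyclohex-2-en-1-yl]deca-3,7-dien-1-yl]furan-2(5H)-one
Product: 22 4-[(3E,7E)-4,8-dimethyl-10-[(1R,6R)-1,2,6-trimethylcyclohex-2-en-1-yl]deca-3,7-dien-1-yl]furan-2(5H)-one (target), via sodium hydroxy enoate 21 (not isolated)
Conditions: NaBH4 (1.5 equiv), EtOH, 0 °C; then aq. HCl to pH 2, rt
Reagents that add atoms: none
Why: Under the basic conditions the hydroxybutenolide is in equilibrium with its open formyl carboxylate, whose aldehyde is reduced by borohydride while the carboxylate shields the enoate from conjugate reduction; acidification lactonises the (Z)-hydroxy acid to the butenolide.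

## Compound list

1 | (2E)-3,7-dimethylocta-2,6-dien-1-yl acetate (geranyl acetate) | CC(C)=CCC/C(C)=C/COC(C)=O | starting material
2 | (2E,6E)-8-hydroxy-3,7-dimethylocta-2,6-dien-1-yl acetate | OC/C(C)=C/CC/C(C)=C/COC(C)=O | intermediate
3 | (2E,6E)-3,7-dimethyl-8-oxoocta-2,6-dien-1-yl acetate | O=C/C(C)=C/CC/C(C)=C/COC(C)=O | intermediate
4 | (2E,6E)-3,7-dimethylnona-2,6,8-trien-1-yl acetate | C=C/C(C)=C/CC/C(C)=C/COC(C)=O | intermediate
5 | 3-(chloromethyl)furan | ClCc1ccoc1 | starting material
6 | furan-3-ylmethylmagnesium chloride | Cl[Mg]Cc1ccoc1 | intermediate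
7 | 3-[(3E,7E)-4,8-dimethyldeca-3,7,9-trien-1-yl]furan | C=C/C(C)=C/CC/C(C)=C/CCc1ccoc1 | intermediate
8 | 9-[(3E,7E)-10-(furan-3-yl)-3,7-dimethyldeca-3,7-dien-1-yl]-9-borabicyclo[3.3.1]nonane | B1(CC/C(C)=C/CC/C(C)=C/CCc2ccoc2)C2CCCC1CCC2 | intermediate
9 | (3E,7E)-10-(furan-3-yl)-3,7-dimethyldeca-3,7-dien-1-ol | OCC/C(C)=C/CC/C(C)=C/CCc1ccoc1 | intermediate
10 | 3-[(3E,7E)-10-iodo-4,8-dimethyldeca-3,7-dien-1-yl]furan | ICC/C(C)=C/CC/C(C)=C/CCc1ccoc1 | intermediate
11 | 2,6-dimethylbenzoic acid | Cc1cccc(C)c1C(=O)O | starting material
12 | dilithium (2,6-dimethylcyclohexa-2,5-dien-1-ylidene)methanediolate | [Li+].[Li+].[O-]C([O-])=C1C(C)=CCC=C1C | intermediate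
13 | 1-[(3E,7E)-10-(furan-3-yl)-3,7-dimethyldeca-3,7-dien-1-yl]-2,6-dimethylcyclohexa-2,5-diene-1-carboxylic acid | CC1=CCC=C(C)C1(CC/C(C)=C/CC/C(C)=C/CCc1ccoc1)C(=O)O | intermediate
14 | (1S,6R)-1-[(3E,7E)-10-(furan-3-yl)-3,7-dimethyldeca-3,7-dien-1-yl]-2,6-dimethylcyclohex-2-ene-1-carboxylic acid | CC1=CCC[C@@H](C)[C@@]1(C(=O)O)CC/C(C)=C/CC/C(C)=C/CCc1ccoc1 | intermediate
15 | [(1S,6R)-1-[(3E,7E)-10-(furan-3-yl)-3,7-dimethyldeca-3,7-dien-1-yl]-2,6-dimethylcyclohex-2-en-1-yl]methanol | CC1=CCC[C@@H](C)[C@@]1(CO)CC/C(C)=C/CC/C(C)=C/CCc1ccoc1 | intermediate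
16 | (1S,6R)-1-[(3E,7E)-10-(furan-3-yl)-3,7-dimethyldeca-3,7-dien-1-yl]-2,6-dimethylcyclohex-2-ene-1-carbaldehyde | CC1=CCC[C@@H](C)[C@@]1(C=O)CC/C(C)=C/CC/C(C)=C/CCc1ccoc1 | intermediate
17 | [(1S,6R)-1-[(3E,7E)-10-(furan-3-yl)-3,7-dimethyldeca-3,7-dien-1-yl]-2,6-dimethylcyclohex-2-en-1-yl]methylidenehydrazine | CC1=CCC[C@@H](C)[C@@]1(C=NN)CC/C(C)=C/CC/C(C)=C/CCc1ccoc1 | intermediate
18 | 3-[(3E,7E)-4,8-dimethyl-10-[(1R,6R)-1,2,6-trimethylcyclohex-2-en-1-yl]deca-3,7-dien-1-yl]furan | CC1=CCC[C@@H](C)[C@@]1(C)CC/C(C)=C/CC/C(C)=C/CCc1ccoc1 | intermediate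
19 | 5-[(3E,7E)-4,8-dimethyl-10-[(1R,6R)-1,2,6-trimethylcyclohex-2-en-1-yl]deca-3,7-dien-1-yl]-2,3,7-trioxabicyclo[2.2.1]hept-5-ene | CC1=CCC[C@@H](C)[C@@]1(C)CC/C(C)=C/CC/C(C)=C/CCC1=CC2OOC1O2 | intermediate
20 | 5-hydroxy-4-[(3E,7E)-4,8-dimethyl-10-[(1R,6R)-1,2,6-trimethylcyclohex-2-en-1-yl]deca-3,7-dien-1-yl]furan-2(5H)-one | CC1=CCC[C@@H](C)[C@@]1(C)CC/C(C)=C/CC/C(C)=C/CCC1=CC(=O)OC1O | intermediate
21 | sodium (2Z)-4-hydroxy-3-[(3E,7E)-4,8-dimethyl-10-[(1R,6R)-1,2,6-trimethylcyclohex-2-en-1-yl]deca-3,7-dien-1-yl]but-2-enoate | CC1=CCC[C@@H](C)[C@@]1(C)CC/C(C)=C/CC/C(C)=C/CC/C(CO)=C/C(=O)[O-].[Na+] | intermediate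
22 | 4-[(3E,7E)-4,8-dimethyl-10-[(1R,6R)-1,2,6-trimethylcyclohex-2-en-1-yl]deca-3,7-dien-1-yl]furan-2(5H)-one | CC1=CCC[C@@H](C)[C@@]1(C)CC/C(C)=C/CC/C(C)=C/CCC1=CC(=O)OC1 | target

## Step count and least certain steps

Total step count: 12. Longest linear sequence: 12 steps (1 → 22); the purchased compounds 5 and 11 enter at steps 3 and 6.

**Step 7 (key step, proposed new method).** Most likely to go wrong: insufficient discrimination between the two enantiotopic ring olefins, slow turnover at a trisubstituted olefin next to a quaternary carbon, or olefin migration in the skipped diene before reduction. Fallback by known chemistry, setting out from 13 and returning at 15: reduction of 13 with LiAlH4 should give the dienyl alcohol F1. Hydroxyl-directed hydrogenation of F1 with the achiral cationic complex [Rh(nbd)(dppb)]BF4 (nbd = norbornadiene, dppb = Ph2P(CH2)4PPh2) under H2 pressure in CH2Cl2, stopped after one equivalent, should give the racemic cis-alcohol F2 with the same relative configuration, the chain olefins being left alone for lack of a directing group. F2 would be resolved by preparative chromatography on a chiral stationary phase to give 15.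

**Step 6.** Most likely to go wrong: sluggish or irregular reduction, because the two ortho methyl groups twist the carboxylate out of the ring plane and strain the planar enediolate; E2 elimination of the homoallylic iodide by lithium amide is the second risk. Fallback, setting out from 10 and returning at 13: the linear nitrile needs no coplanarity, so purchased 2,6-dimethylbenzonitrile would be reduced (Li, NH3, t-BuOH 1 equiv, THF, −78 °C) and the nitrile-stabilised anion alkylated with 10 to give the dienyl nitrile F3. Reduction with i-Bu2AlH would give the dienyl aldehyde F4, and oxidation with Ag2O/NaOH would give 13.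

**Step 4.** Most likely to go wrong: loss of regiocontrol on the conjugated diene (1,4-addition to an allylborane or a second hydroboration), which would also scramble the adjacent (E)-olefin. Fallback, setting out from 2 (isolated by chromatography after the SeO2 stage of step 1) and returning at 9: C1′ is brought in by SN2 instead. CBr4/PPh3 would give the allylic bromide F5. The hydroxymethyl-anion equivalent (i-PrO)Me2SiCH2MgCl with CuI (cat.) at −78 °C should displace the bromide in preference to the acetate and give the silane F6. Grignard reagent 6 with Li2CuCl4 at the acetate would give the furyl silane F7, and Tamao oxidation (H2O2, KF, KHCO3, THF/MeOH) would give 9.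

**Step 10.** Most likely to go wrong: slow hydrazone formation at the hindered formyl group, and losses on long heating in KOH. Fallback, setting out from 15 and returning at 18: MsCl/Et3N would give the mesylate F8, which LiEt3BH in refluxing THF should reduce by direct hydride displacement, again without a radical at the neopentyl carbon.

## Further compounds

F1 | step 7 | [1-[(3E,7E)-10-(furan-3-yl)-3,7-dimethyldeca-3,7-dien-1-yl]-2,6-dimethylcyclohexa-2,5-dien-1-yl]methanol | CC1=CCC=C(C)C1(CO)CC/C(C)=C/CC/C(C)=C/CCc1ccoc1
F2 | step 7 | rac-[(1S,6R)-1-[(3E,7E)-10-(furan-3-yl)-3,7-dimethyldeca-3,7-dien-1-yl]-2,6-dimethylcyclohex-2-en-1-yl]methanol (racemate, one enantiomer drawn) | CC1=CCC[C@@H](C)[C@@]1(CO)CC/C(C)=C/CC/C(C)=C/CCc1ccoc1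
F3 | step 6 | 1-[(3E,7E)-10-(furan-3-yl)-3,7-dimethyldeca-3,7-dien-1-yl]-2,6-dimethylcyclohexa-2,5-diene-1-carbonitrile | CC1=CCC=C(C)C1(C#N)CC/C(C)=C/CC/C(C)=C/CCc1ccoc1
F4 | step 6 | 1-[(3E,7E)-10-(furan-3-yl)-3,7-dimethyldeca-3,7-dien-1-yl]-2,6-dimethylcyclohexa-2,5-diene-1-carbaldehyde | CC1=CCC=C(C)C1(C=O)CC/C(C)=C/CC/C(C)=C/CCc1ccoc1
F5 | step 4 | (2E,6E)-8-bromo-3,7-dimethylocta-2,6-dien-1-yl acetate | BrC/C(C)=C/CC/C(C)=C/COC(C)=O
F6 | step 4 | (2E,6E)-9-[dimethyl(propan-2-yloxy)silyl]-3,7-dimethylnona-2,6-dien-1-yl acetate | CC(C)O[Si](C)(C)CC/C(C)=C/CC/C(C)=C/COC(C)=O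
F7 | step 4 | [(3E,7E)-10-(furan-3-yl)-3,7-dimethyldeca-3,7-dien-1-yl]dimethyl(propan-2-yloxy)silane | CC(C)O[Si](C)(C)CC/C(C)=C/CC/C(C)=C/CCc1ccoc1
F8 | step 10 | [(1S,6R)-1-[(3E,7E)-10-(furan-3-yl)-3,7-dimethyldeca-3,7-dien-1-yl]-2,6-dimethylcyclohex-2-en-1-yl]methyl methanesulfonate | CC1=CCC[C@@H](C)[C@@]1(COS(C)(=O)=O)CC/C(C)=C/CC/C(C)=C/CCc1ccoc1
A1 | alternative 1 | 2-[(3E,7E)-10-(furan-3-yl)-3,7-dimethyldeca-3,7-dien-1-yl]cyclohex-2-en-1-one | O=C1CCCC=C1CC/C(C)=C/CC/C(C)=C/CCc1ccoc1
A2 | alternative 1 | (2R,3R)-2-[(3E,7E)-10-(furan-3-yl)-3,7-dimethyldeca-3,7-dien-1-yl]-2,3-dimethylcyclohexan-1-one | O=C1CCC[C@@H](C)[C@@]1(C)CC/C(C)=C/CC/C(C)=C/CCc1ccoc1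
A3 | alternative 1 | (5R,6R)-6-[(3E,7E)-10-(furan-3-yl)-3,7-dimethyldeca-3,7-dien-1-yl]-5,6-dimethylcyclohex-1-en-1-yl trifluoromethanesulfonate | FC(F)(F)S(=O)(=O)OC1=CCC[C@@H](C)[C@@]1(C)CC/C(C)=C/CC/C(C)=C/CCc1ccoc1
A4 | alternative 2 | (1S,4R)-2,3,4-trimethylcyclohex-2-en-1-ol | O[C@H]1CC[C@@H](C)C(C)=C1C
A5 | alternative 2 | ethyl 2-[(1R,6R)-1,2,6-trimethylcyclohex-2-en-1-yl]acetate | CC1=CCC[C@@H](C)[C@@]1(C)CC(=O)OCC
A6 | alternative 3 | 3-[(3E,7E,11E)-4,8,12,16-tetramethylheptadeca-3,7,11,15-tetraen-1-yl]furan | CC(C)=CCC/C(C)=C/CC/C(C)=C/CC/C(C)=C/CCc1ccoc1
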